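**Retrosynthetic overview**
- The target is reached from ring A aryl ketone 20 by hydride reduction, hydrogenolysis (four benzyl ethers and the carbinol C–O bond) and desilylation.
- Ring A is the only ring made. Its bonds C1–C2 and C5–C6 are formed by an Alder–Rickert reaction of silyloxydiene 6 with ynone 18, with loss of ethene.
- The strategy rests on the O–C3–C4(H)–C5–O unit of ring A (C3–OH, C5–OMe). It is the ketone and enol ether of 3-methoxycyclohex-2-enone, whose α′ carbon becomes C2 and takes the benzyl group by enolate alkylation.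
- Diene 6 comes from 3-methoxycyclohex-2-enone by α′-benzylation and kinetic silyl dienol ether formation.
- Ynone 18 comes from 5-bromo-2-hydroxybenzyl alcohol (ring B) by propargylation, Negishi benzylation and acyl Sonogashira coupling.

Key step: step 9

Assumption: ring A is numbered C1 (CH2CH2–ring B chain), C2 and C6 (4-hydroxybenzyl groups), C3 (OH), C4 (H), C5 (OMe); the target is achiral, and intermediates with a stereocentre (4, 19, 21) are used as racemates.

**Step 1**
Reactants: 1 3-methoxycyclohex-2-en-1-one; 2 4-(benzyloxy)benzyl bromide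
Product: 4 6-[4-(benzyloxy)benzyl]-3-methoxycyclohex-2-en-1-one (racemic), via lithium dienolate 3 (not isolated)
Conditions: LiN(i-Pr)2, THF, −78 °C; then 2, −78 °C to rt
Reagents that add atoms: none
Why: LiN(i-Pr)2 removes the kinetic α′ proton at C6 of the vinylogous ester, and the cross-conjugated enolate 3 is C-alkylated by the reactive benzylic bromide (Stork–Danheiser α′-alkylation), the new C6 stereocentre being formed as a racemate that is flattened again in step 2.

**Step 2**
Reactants: 4 6-[4-(benzyloxy)benzyl]-3-methoxycyclohex-2-en-1-one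
Product: 6 1-[4-(benzyloxy)benzyl]-2-[(tert-butyldimethylsilyl)oxy]-4-methoxycyclohexa-1,3-diene, via lithium dienolate 5 (not isolated)
Conditions: LiN(i-Pr)2, THF, −78 °C; then t-BuMe2SiCl, DMPU, −78 to 0 °C; non-aqueous work-up, used crude
Reagents that add atoms: tert-butyldimethylsilyl chloride, CC(C)(C)[Si](C)(C)Cl
Why: A second kinetic α′-deprotonation at the remaining C6–H gives dienolate 5, whose oxygen is silylated by the silyl chloride in the presence of DMPU (kinetic silyl enol ether formation), which fixes the diene as C(benzyl)=C(OSi)–CH=C(OMe).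

**Step 3**
Reactants: 7 5-bromo-2-hydroxybenzyl alcohol
Product: 8 [2-(benzyloxy)-5-bromophenyl]methanol
Conditions: BnBr, K2CO3, acetone, reflux
Reagents that add atoms: benzyl bromide, BrCc1ccccc1
Why: K2CO3 deprotonates only the phenol, so the phenoxide alone is benzylated and the benzylic alcohol stays free (Williamson ether synthesis).

**Step 4**
Reactants: 8 [2-(benzyloxy)-5-bromophenyl]methanol
Product: 9 1-(benzyloxy)-4-bromo-2-(bromomethyl)benzene
Conditions: PBr3, CH2Cl2, 0 °C
Reagents that add atoms: phosphorus tribromide, BrP(Br)Br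
Why: PBr3 converts the primary benzylic alcohol into the bromide by SN2 displacement of the phosphite ester at 0 °C, conditions under which the aryl benzyl ether and the aryl bromide are inert.

**Step 5**
Reactants: 9 1-(benzyloxy)-4-bromo-2-(bromomethyl)benzene; 10 trimethyl(prop-1-yn-1-yl)silane
Product: 12 {4-[2-(benzyloxy)-5-bromophenyl]but-1-yn-1-yl}trimethylsilane, via lithiated silylpropyne 11 (not isolated)
Conditions: 10, n-BuLi, THF, −78 to −20 °C; then 9, −78 to 0 °C
Reagents that add atoms: none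
Why: Deprotonated 1-(trimethylsilyl)propyne reacts with the benzylic bromide at its propargylic carbon (SN2 alkylation of a silyl-capped propargyl anion), the silyl group disfavouring attack through the allenyl terminus, and no alkyllithium is left to exchange with the aryl bromide.

**Step 6**
Reactants: 12 {4-[2-(benzyloxy)-5-bromophenyl]but-1-yn-1-yl}trimethylsilane; 13 4-(benzyloxy)benzyl chloride
Product: 15 (4-{2-(benzyloxy)-5-[4-(benzyloxy)benzyl]phenyl}but-1-yn-1-yl)trimethylsilane, via benzylzinc chloride 14 (not isolated)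
Conditions: 13, Zn dust, LiCl, THF, rt; then 12, Pd(OAc)2 (cat.), SPhos (cat.), THF, rt to 50 °C
Reagents that add atoms: none
Why: Zinc inserts into the benzylic C–Cl bond in the presence of LiCl, and the resulting benzylzinc 14 couples with the aryl bromide at zerovalent palladium (Negishi cross-coupling), which tolerates the silylalkyne and the benzyl ethers.

**Step 7**
Reactants: 15 (4-{2-(benzyloxy)-5-[4-(benzyloxy)benzyl]phenyl}but-1-yn-1-yl)trimethylsilane
Product: 16 1-(benzyloxy)-4-[4-(benzyloxy)benzyl]-2-(but-3-yn-1-yl)benzene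
Conditions: K2CO3 (cat.), MeOH/THF, rt
Reagents that add atoms: none
Why: Methoxide generated from K2CO3 in methanol attacks silicon and releases the acetylide, which is protonated by the solvent (base-catalysed protodesilylation of an alkynylsilane).

**Step 8**
Reactants: 16 1-(benzyloxy)-4-[4-(benzyloxy)benzyl]-2-(but-3-yn-1-yl)benzene; 17 4-(benzyloxy)benzoyl chloride
Product: 18 5-{2-(benzyloxy)-5-[4-(benzyloxy)benzyl]phenyl}-1-[4-(benzyloxy)phenyl]pent-2-yn-1-one
Conditions: PdCl2(PPh3)2 (cat.), CuI (cat.), Et3N, THF, rt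
Reagents that add atoms: none
Why: The copper acetylide formed with CuI and Et3N transmetallates to the acylpalladium species from the acid chloride, and reductive elimination gives the ynone at room temperature (acyl Sonogashira coupling).

**Step 9**
Reactants: 6 1-[4-(benzyloxy)benzyl]-2-[(tert-butyldimethylsilyl)oxy]-4-methoxycyclohexa-1,3-diene; 18 5-{2-(benzyloxy)-5-[4-(benzyloxy)benzyl]phenyl}-1-[4-(benzyloxy)phenyl]pent-2-yn-1-one
Product: 20 [4-(benzyloxy)phenyl]{2-(2-{2-(benzyloxy)-5-[4-(benzyloxy)benzyl]phenyl}ethyl)-3-[4-(benzyloxy)benzyl]-4-[(tert-butyldimethylsilyl)oxy]-6-methoxyphenyl}methanone, via bicyclo[2.2.2]octa-2,5-diene adduct 19 (not isolated)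
Conditions: 6 (excess), mesitylene (concentrated), 160–180 °C, sealed tube, Ar
Reagents that add atoms: none
Why: The electron-rich silyloxy-methoxy diene 6 and ynone 18 should undergo a thermal normal-electron-demand (4+2) cycloaddition to the bicyclo[2.2.2]octa-2,5-diene 19, which at the same temperature undergoes a retro-(4+2) reaction that expels the saturated CH2–CH2 bridge of the former cyclohexadiene as ethene (Alder–Rickert reaction). The closest known reaction type is the Alder–Rickert benzannulation of 1-methoxy-3-silyloxycyclohexa-1,3-dienes with acetylenic ketones and esters, which gives resorcinol monomethyl ether derivatives. Ring A, the only ring formed, is closed by this intermolecular cycloaddition, which makes C1–C2 and C5–C6 in one operation, and aromatisation makes the loss of ethene irreversible. No stereocentre survives, because the two bridgehead centres of racemic 19 become sp2 carbons of ring A. The step needs one regiochemistry, the benzyl-bearing diene terminus to the ynone β-carbon and the methoxy-bearing terminus to the carbonyl-bearing α-carbon; the silyloxy group directly and the methoxy group through the diene both raise the HOMO coefficient at the benzyl-bearing terminus, which therefore pairs with the electrophilic β-carbon. The two fully substituted bridgeheads slow the addition, hence the high temperature, the high concentration and the excess of 6.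

**Step 10**
Reactants: 20 the ring A aryl ketone from step 9
Product: 21 [4-(benzyloxy)phenyl]{2-(2-{2-(benzyloxy)-5-[4-(benzyloxy)benzyl]phenyl}ethyl)-3-[4-(benzyloxy)benzyl]-4-[(tert-butyldimethylsilyl)oxy]-6-methoxyphenyl}methanol (racemic)
Conditions: LiAlH4, THF, 0 °C to rt
Reagents that add atoms: none
Why: LiAlH4 is small and reactive enough to add hydride to the di-ortho-substituted diaryl ketone (hydride reduction), the aryl silyl ether and benzyl ethers being stable at 0 °C, and the new carbinol stereocentre is racemic and disappears in step 11.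

**Step 11**
Reactants: 21 the diarylcarbinol from step 10
Product: 22 2-{2-[3-[(tert-butyldimethylsilyl)oxy]-2,6-bis(4-hydroxybenzyl)-5-methoxyphenyl]ethyl}-4-(4-hydroxybenzyl)phenol
Conditions: H2 (3 bar), 10% Pd/C, EtOAc/AcOH, rt
Reagents that add atoms: none
Why: Palladium-catalysed hydrogenolysis cleaves the four benzyl ethers and, assisted by acetic acid, the doubly benzylic C–O bond of the electron-rich diarylcarbinol, while the aryl silyl ether, the methyl ether and the arene rings should be unaffected at room temperature.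

**Step 12**
Reactants: 22 the silyl ether from step 11
Product: 23 2-{2-[3-hydroxy-2,6-bis(4-hydroxybenzyl)-5-methoxyphenyl]ethyl}-4-(4-hydroxybenzyl)phenol (target)
Conditions: Bu4NF, AcOH, THF, 0 °C to rt
Reagents that add atoms: none
Why: Fluoride attacks silicon and releases the phenoxide (fluoride-induced desilylation of an aryl silyl ether), and acetic acid buffering keeps the polyphenol from being handled as its phenoxide.

**Compound list**
1 | 3-methoxycyclohex-2-en-1-one | COC1=CC(=O)CCC1 | starting material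
2 | 4-(benzyloxy)benzyl bromide | BrCc1ccc(OCc2ccccc2)cc1 | starting material
3 | lithium 5-methoxycyclohexa-1,5-dien-1-olate | [Li]OC1=CCCC(OC)=C1 | intermediate
4 | 6-[4-(benzyloxy)benzyl]-3-methoxycyclohex-2-en-1-one (racemic) | COC1=CC(=O)C(Cc2ccc(OCc3ccccc3)cc2)CC1 | intermediate
5 | lithium 2-[4-(benzyloxy)benzyl]-5-methoxycyclohexa-1,5-dien-1-olate | [Li]OC1=C(Cc2ccc(OCc3ccccc3)cc2)CCC(OC)=C1 | intermediate
6 | 1-[4-(benzyloxy)benzyl]-2-[(tert-butyldimethylsilyl)oxy]-4-methoxycyclohexa-1,3-diene | COC1=CC(O[Si](C)(C)C(C)(C)C)=C(Cc2ccc(OCc3ccccc3)cc2)CC1 | intermediate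
7 | 5-bromo-2-hydroxybenzyl alcohol | OCc1cc(Br)ccc1O | starting material
8 | [2-(benzyloxy)-5-bromophenyl]methanol | OCc1cc(Br)ccc1OCc1ccccc1 | intermediate
9 | 1-(benzyloxy)-4-bromo-2-(bromomethyl)benzene | BrCc1cc(Br)ccc1OCc1ccccc1 | intermediate
10 | trimethyl(prop-1-yn-1-yl)silane | CC#C[Si](C)(C)C | starting material
11 | [3-(trimethylsilyl)prop-2-yn-1-yl]lithium | [Li]CC#C[Si](C)(C)C | intermediate
12 | {4-[2-(benzyloxy)-5-bromophenyl]but-1-yn-1-yl}trimethylsilane | C[Si](C)(C)C#CCCc1cc(Br)ccc1OCc1ccccc1 | intermediate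
13 | 4-(benzyloxy)benzyl chloride | ClCc1ccc(OCc2ccccc2)cc1 | starting material
14 | [4-(benzyloxy)benzyl]zinc chloride | Cl[Zn]Cc1ccc(OCc2ccccc2)cc1 | intermediate
15 | (4-{2-(benzyloxy)-5-[4-(benzyloxy)benzyl]phenyl}but-1-yn-1-yl)trimethylsilane | C[Si](C)(C)C#CCCc1cc(Cc2ccc(OCc3ccccc3)cc2)ccc1OCc1ccccc1 | intermediate
16 | 1-(benzyloxy)-4-[4-(benzyloxy)benzyl]-2-(but-3-yn-1-yl)benzene | C#CCCc1cc(Cc2ccc(OCc3ccccc3)cc2)ccc1OCc1ccccc1 | intermediate
17 | 4-(benzyloxy)benzoyl chloride | O=C(Cl)c1ccc(OCc2ccccc2)cc1 | starting material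
18 | 5-{2-(benzyloxy)-5-[4-(benzyloxy)benzyl]phenyl}-1-[4-(benzyloxy)phenyl]pent-2-yn-1-one | O=C(C#CCCc1cc(Cc2ccc(OCc3ccccc3)cc2)ccc1OCc1ccccc1)c1ccc(OCc2ccccc2)cc1 | intermediate
19 | {3-(2-{2-(benzyloxy)-5-[4-(benzyloxy)benzyl]phenyl}ethyl)-4-[4-(benzyloxy)benzyl]-5-[(tert-butyldimethylsilyl)oxy]-1-methoxybicyclo[2.2.2]octa-2,5-dien-2-yl}[4-(benzyloxy)phenyl]methanone (racemic) | COC12CCC(Cc3ccc(OCc4ccccc4)cc3)(C(O[Si](C)(C)C(C)(C)C)=C1)C(CCc1cc(Cc3ccc(OCc4ccccc4)cc3)ccc1OCc1ccccc1)=C2C(=O)c1ccc(OCc2ccccc2)cc1 | intermediate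
20 | [4-(benzyloxy)phenyl]{2-(2-{2-(benzyloxy)-5-[4-(benzyloxy)benzyl]phenyl}ethyl)-3-[4-(benzyloxy)benzyl]-4-[(tert-butyldimethylsilyl)oxy]-6-methoxyphenyl}methanone | COc1cc(O[Si](C)(C)C(C)(C)C)c(Cc2ccc(OCc3ccccc3)cc2)c(CCc2cc(Cc3ccc(OCc4ccccc4)cc3)ccc2OCc2ccccc2)c1C(=O)c1ccc(OCc2ccccc2)cc1 | intermediate
21 | [4-(benzyloxy)phenyl]{2-(2-{2-(benzyloxy)-5-[4-(benzyloxy)benzyl]phenyl}ethyl)-3-[4-(benzyloxy)benzyl]-4-[(tert-butyldimethylsilyl)oxy]-6-methoxyphenyl}methanol (racemic) | COc1cc(O[Si](C)(C)C(C)(C)C)c(Cc2ccc(OCc3ccccc3)cc2)c(CCc2cc(Cc3ccc(OCc4ccccc4)cc3)ccc2OCc2ccccc2)c1C(O)c1ccc(OCc2ccccc2)cc1 | intermediate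
22 | 2-{2-[3-[(tert-butyldimethylsilyl)oxy]-2,6-bis(4-hydroxybenzyl)-5-methoxyphenyl]ethyl}-4-(4-hydroxybenzyl)phenol | COc1cc(O[Si](C)(C)C(C)(C)C)c(Cc2ccc(O)cc2)c(CCc2cc(Cc3ccc(O)cc3)ccc2O)c1Cc1ccc(O)cc1 | intermediate
23 | 2-{2-[3-hydroxy-2,6-bis(4-hydroxybenzyl)-5-methoxyphenyl]ethyl}-4-(4-hydroxybenzyl)phenol | COc1cc(O)c(Cc2ccc(O)cc2)c(CCc2cc(Cc3ccc(O)cc3)ccc2O)c1Cc1ccc(O)cc1 | target

**Totals**
Total step count: 12.
Longest linear sequence: 10 steps (7 to 23 through steps 3–8 and 9–12); the diene arm is 2 steps before the convergence.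

**Steps most likely to fail**

1. Step 9. The cycloaddition may be too slow for a β-alkyl ynone whose carbonyl is deactivated by the 4-alkoxyphenyl donor and which must bond to a fully substituted diene terminus. Thermal hydrogen shifts in the diene, loss of the silyl group, or isomerisation of the ynone at its propargylic CH2 could then win. The fallback sets out from alkyne 16 and diene 6 and comes back at carbinol 21. Alkyne 16 would be lithiated (n-BuLi, THF, −78 °C) and formylated with DMF to give 5-{2-(benzyloxy)-5-[4-(benzyloxy)benzyl]phenyl}pent-2-ynal F1. This smaller and more electrophilic dienophile should add to 6 at lower temperature (toluene, 110–130 °C) with the same regiochemistry, through the bicyclo[2.2.2]octa-2,5-diene-2-carbaldehyde adduct F2. Loss of ethene would give 2-(2-{2-(benzyloxy)-5-[4-(benzyloxy)benzyl]phenyl}ethyl)-3-[4-(benzyloxy)benzyl]-4-[(tert-butyldimethylsilyl)oxy]-6-methoxybenzaldehyde F3. Addition of 4-(benzyloxy)phenylmagnesium bromide (THF, 0 °C) to F3 should give 21 directly, so step 10 is not needed.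

2. Step 2. Deprotonation at the γ carbon (C4), or enolate equilibration during a slow silylation, would deliver the linearly conjugated silyloxydiene isomer, and the silyl dienol ether may hydrolyse back to 4 on isolation. The fallback sets out from 1 and comes back at 6, defining the enol ether position by reduction and not by deprotonation. The kinetic enolate of 1 (LiN(i-Pr)2, THF, −78 °C) would be added to 4-(benzyloxy)benzaldehyde to give the aldol 6-{[4-(benzyloxy)phenyl](hydroxy)methyl}-3-methoxycyclohex-2-en-1-one F4. Mesylation (MsCl, Et3N, CH2Cl2, 0 °C) would give the mesylate of that aldol F5, and DBU would eliminate it to (E)-6-[4-(benzyloxy)benzylidene]-3-methoxycyclohex-2-en-1-one F6. 1,4-Hydrosilylation of the arylidene enone of F6 (t-BuMe2SiH, RhCl(PPh3)3 cat., toluene, 60–80 °C) should place hydrogen on the benzylic carbon and silicon on oxygen, giving 6 as a single regioisomer. The electron-rich methoxy-substituted double bond should not accept hydride.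

3. Step 11. Hydrogenolysis of the hindered carbinol C–O bond may stall after debenzylation. Stronger acid to force it could cause Friedel–Crafts capture of the benzhydryl cation by ring B or loss of the silyl ether. The fallback sets out from 21 and comes back at 22. Ionic deoxygenation of 21 (Et3SiH, CF3CO2H, CH2Cl2, −20 to 0 °C) should give tert-butyl{[3-(2-{2-(benzyloxy)-5-[4-(benzyloxy)benzyl]phenyl}ethyl)-2,4-bis[4-(benzyloxy)benzyl]-5-methoxyphenyl]oxy}dimethylsilane F7, since hydride transfer to the stabilised diarylmethyl cation is fast. Neutral hydrogenolysis of F7 (H2, 10% Pd/C, EtOAc/EtOH, rt) would then remove only the four benzyl groups and give 22.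

**Further compounds**
F1 | step 9 | 5-{2-(benzyloxy)-5-[4-(benzyloxy)benzyl]phenyl}pent-2-ynal | O=CC#CCCc1cc(Cc2ccc(OCc3ccccc3)cc2)ccc1OCc1ccccc1
F2 | step 9 | 3-(2-{2-(benzyloxy)-5-[4-(benzyloxy)benzyl]phenyl}ethyl)-4-[4-(benzyloxy)benzyl]-5-[(tert-butyldimethylsilyl)oxy]-1-methoxybicyclo[2.2.2]octa-2,5-diene-2-carbaldehyde (racemic) | COC12CCC(Cc3ccc(OCc4ccccc4)cc3)(C(O[Si](C)(C)C(C)(C)C)=C1)C(CCc1cc(Cc3ccc(OCc4ccccc4)cc3)ccc1OCc1ccccc1)=C2C=O
F3 | step 9 | 2-(2-{2-(benzyloxy)-5-[4-(benzyloxy)benzyl]phenyl}ethyl)-3-[4-(benzyloxy)benzyl]-4-[(tert-butyldimethylsilyl)oxy]-6-methoxybenzaldehyde | COc1cc(O[Si](C)(C)C(C)(C)C)c(Cc2ccc(OCc3ccccc3)cc2)c(CCc2cc(Cc3ccc(OCc4ccccc4)cc3)ccc2OCc2ccccc2)c1C=O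
F4 | step 2 | 6-{[4-(benzyloxy)phenyl](hydroxy)methyl}-3-methoxycyclohex-2-en-1-one (mixture of diastereomers) | COC1=CC(=O)C(C(O)c2ccc(OCc3ccccc3)cc2)CC1
F5 | step 2 | [4-(benzyloxy)phenyl](4-methoxy-2-oxocyclohex-3-en-1-yl)methyl methanesulfonate (mixture of diastereomers) | COC1=CC(=O)C(C(OS(C)(=O)=O)c2ccc(OCc3ccccc3)cc2)CC1
F6 | step 2 | (E)-6-[4-(benzyloxy)benzylidene]-3-methoxycyclohex-2-en-1-one | COC1=CC(=O)/C(=C/c2ccc(OCc3ccccc3)cc2)CC1
F7 | step 11 | tert-butyl{[3-(2-{2-(benzyloxy)-5-[4-(benzyloxy)benzyl]phenyl}ethyl)-2,4-bis[4-(benzyloxy)benzyl]-5-methoxyphenyl]oxy}dimethylsilane | COc1cc(O[Si](C)(C)C(C)(C)C)c(Cc2ccc(OCc3ccccc3)cc2)c(CCc2cc(Cc3ccc(OCc4ccccc4)cc3)ccc2OCc2ccccc2)c1Cc1ccc(OCc2ccccc2)cc1
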